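The two aryl–CH2 bonds at C3 and C5 of ring A (the methoxylated ring, with C1 bearing the ketone) are the disconnection. Both prenyl groups should arrive in one operation by a double aromatic Claisen rearrangement of bis(1,1-dimethylallyl) ether 13, a 4-methoxy-2,6-dialkoxybenzophenone whose ring B phenol is masked as a pivalate. The step exploits the substitution pattern around O2 and O6. Each ether oxygen has one ortho carbon occupied (C1, carrying the aroyl group) and one free (C3 or C5), so the allyl units can only land where the target needs them. Allylic transposition gives linear prenyl groups and unveils the two ketone-chelated phenols.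

Key step: step 6

Remark on the chemistry: ring A is numbered from the carbonyl-bearing carbon (OH at C2 and C6, prenyl at C3 and C5, OMe at C4), and ring B is the 3-hydroxyphenyl ring. The target has no stereocentre and no stereogenic alkene. The ring B phenol is carried as a pivalate because an aryl ester cannot enter the etherification or the rearrangement, should tolerate AlCl3, BCl3, DBU and heat, and leaves by mild methanolysis. Step 4 installs two propargyl groups and therefore consumes two molar equivalents of alcohol 8.

Step 1
Reactants: 1 3-hydroxybenzoic acid
Product: 2 3-(pivaloyloxy)benzoic acid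
Conditions: PivCl (1.2 equiv), aq. NaOH (2.2 equiv), THF/H2O, 0 °C; then HCl to pH 2
Reagents that add atoms: pivaloyl chloride, CC(C)(C)C(=O)Cl
Why: Schotten–Baumann O-acylation, in which the phenoxide of the dianion is acylated, any mixed anhydride at the carboxylate is hydrolysed by the aqueous base, and the hindered aryl pivalate survives the cold work-up.

Step 2
Reactants: 2 3-(pivaloyloxy)benzoic acid; 3 1,3,5-trimethoxybenzene
Product: 5 3-(2,4,6-trimethoxybenzoyl)phenyl pivalate, via acid chloride 4 (not isolated)
Conditions: (COCl)2, cat. DMF, CH2Cl2, 0 °C → rt, evaporate; then 3, AlCl3 (1.2 equiv), CH2Cl2, 0 °C; ice/1 M HCl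
Reagents that add atoms: none
Why: Friedel–Crafts acylation of a highly nucleophilic, threefold-symmetric arene, whose three ring CH positions are equivalent, by the aroyl chloride made in the flask; the ketone product is deactivated towards a second acylation and the pivalate should tolerate AlCl3 at 0 °C.

Step 3
Reactants: 5 3-(2,4,6-trimethoxybenzoyl)phenyl pivalate
Product: 7 3-(2,6-dihydroxy-4-methoxybenzoyl)phenyl pivalate, via mono-phenol 6 (not isolated)
Conditions: BCl3 (1 M in CH2Cl2, 5 equiv), CH2Cl2, −10 °C → rt; H2O quench
Reagents that add atoms: none
Why: Chelation-directed aryl methyl ether cleavage, in which boron bound to the ketone oxygen engages the neighbouring methoxy oxygen in a six-membered chelate and chloride removes the methyl group, first at O2 and, after the carbonyl turns towards O6, at the second ortho position, while the C4 methoxy group (no chelate possible) and the pivalate react only slowly with BCl3 at room temperature.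

Step 4
Reactants: 7 3-(2,6-dihydroxy-4-methoxybenzoyl)phenyl pivalate; 8 2-methylbut-3-yn-2-ol (2.6 equiv in all, one equivalent per phenol plus a small excess)
Product: 11 3-[4-methoxy-2,6-bis(2-methylbut-3-yn-2-yloxy)benzoyl]phenyl pivalate, via propargyl trifluoroacetate 9 (not isolated), via mono-propargyl ether 10 (not isolated)
Conditions: 8 (2.6 equiv), (CF3CO)2O (2.6 equiv), DBU (3.2 equiv), MeCN, −5 °C; the solution added to 7, DBU (2.4 equiv), CuCl2·2H2O (cat.), MeCN, −5 → 0 °C
Reagents that add atoms: 2-methylbut-3-yn-2-ol (the second equivalent, likewise converted in the flask into trifluoroacetate 9), CC(C)(O)C#C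
Why: Copper-catalysed propargylic etherification run twice on the same substrate, in which each molecule of the tertiary trifluoroacetate is ionised through a copper acetylide and a DBU-generated phenoxide attacks the tertiary carbon, first at one ortho oxygen (giving 10) and then at the other; it runs at 0 °C, below the onset of propargyl Claisen rearrangement, suits electron-poor phenoxides such as those of an acyl-substituted diphenol, and leaves the hindered aryl pivalate alone.

Step 5
Reactants: 11 3-[4-methoxy-2,6-bis(2-methylbut-3-yn-2-yloxy)benzoyl]phenyl pivalate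
Product: 13 3-[4-methoxy-2,6-bis(2-methylbut-3-en-2-yloxy)benzoyl]phenyl pivalate, via ene-yne 12 (not isolated)
Conditions: H2 (1 atm), Pd/CaCO3 poisoned with Pb(OAc)2, quinoline, EtOAc, rt, stopped after 2 equiv H2; concentrated below 30 °C
Reagents that add atoms: none
Why: Lindlar semihydrogenation, in which the poisoned palladium surface reduces terminal alkynes much faster than the resulting monosubstituted alkenes, so stopping at two equivalents of hydrogen should leave the vinyl groups, the diaryl ketone, the ester and the arenes untouched.

Step 6
Reactants: 13 3-[4-methoxy-2,6-bis(2-methylbut-3-en-2-yloxy)benzoyl]phenyl pivalate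
Product: 15 3-[2,6-dihydroxy-4-methoxy-3,5-bis(3-methylbut-2-enyl)benzoyl]phenyl pivalate, via mono-rearranged phenol 14 (not isolated)
Conditions: PhNEt2 (degassed), 135 °C, Ar; amine removed by chromatography
Reagents that add atoms: none
Why: Each O–CMe2–CH=CH2 unit reorganises in a concerted (3,3)-sigmatropic shift: in a chair-shaped six-atom array the =CH2 terminus bonds to the neighbouring ring CH (C3 for the O2 ether, C5 for the O6 ether) as the O–CMe2 bond breaks, and the 6-prenylcyclohexa-2,4-dienone so formed tautomerises to the phenol. This is the aromatic Claisen rearrangement of tertiary allyl aryl ethers, a standard entry to ortho-prenylphenols, and the allylic transposition converts each tertiary ether into a linear 3-methylbut-2-enyl group. No ring is closed and no stereocentre or stereogenic alkene is formed, so only site selectivity and chemoselectivity matter. Site selectivity is secured by the substrate: the second ortho carbon of each ether is C1, which carries the aroyl group and cannot rearomatise after allyl transfer, so C3 and C5 are the only productive acceptors. Chemoselectivity against heterolysis of the tertiary allylic C–O bond (loss of isoprene) and against acid-induced chroman formation from the new ortho-prenyl phenols is secured by the weakly basic amine solvent, while the geminal methyl groups and relief of crowding around the ketone keep the temperature moderate. The ring B oxygen is acylated and takes no part, and the temperature stays below the range in which ortho-prenyl phenols isomerise further.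

Step 7
Reactants: 15 3-[2,6-dihydroxy-4-methoxy-3,5-bis(3-methylbut-2-enyl)benzoyl]phenyl pivalate
Product: 16 [2,6-dihydroxy-4-methoxy-3,5-bis(3-methylbut-2-enyl)phenyl](3-hydroxyphenyl)methanone
Conditions: K2CO3 (cat., 0.5 equiv), MeOH, rt; aq. NH4Cl work-up
Reagents that add atoms: none
Why: Base-catalysed transesterification (methanolysis) of an aryl ester, in which methoxide attacks the pivalate carbonyl and expels the ring B phenoxide, while the ring A phenoxides, the prenyl groups and the aryl methyl ether are inert and the buffered work-up avoids acid-induced cyclisation.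

Compound list
1 | 3-hydroxybenzoic acid | OC(=O)c1cccc(O)c1 | starting material
2 | 3-(pivaloyloxy)benzoic acid | CC(C)(C)C(=O)Oc1cccc(C(=O)O)c1 | intermediate
3 | 1,3,5-trimethoxybenzene | COc1cc(OC)cc(OC)c1 | starting material
4 | 3-(pivaloyloxy)benzoyl chloride | CC(C)(C)C(=O)Oc1cccc(C(=O)Cl)c1 | intermediate
5 | 3-(2,4,6-trimethoxybenzoyl)phenyl pivalate | COc1cc(OC)c(C(=O)c2cccc(OC(=O)C(C)(C)C)c2)c(OC)c1 | intermediate
6 | 3-(2-hydroxy-4,6-dimethoxybenzoyl)phenyl pivalate (held as its boron chelate in the flask) | COc1cc(O)c(C(=O)c2cccc(OC(=O)C(C)(C)C)c2)c(OC)c1 | intermediate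
7 | 3-(2,6-dihydroxy-4-methoxybenzoyl)phenyl pivalate | COc1cc(O)c(C(=O)c2cccc(OC(=O)C(C)(C)C)c2)c(O)c1 | intermediate
8 | 2-methylbut-3-yn-2-ol | CC(C)(O)C#C | starting material
9 | 2-methylbut-3-yn-2-yl trifluoroacetate | CC(C)(OC(=O)C(F)(F)F)C#C | intermediate
10 | 3-[2-hydroxy-4-methoxy-6-(2-methylbut-3-yn-2-yloxy)benzoyl]phenyl pivalate | COc1cc(O)c(C(=O)c2cccc(OC(=O)C(C)(C)C)c2)c(OC(C)(C)C#C)c1 | intermediate
11 | 3-[4-methoxy-2,6-bis(2-methylbut-3-yn-2-yloxy)benzoyl]phenyl pivalate | COc1cc(OC(C)(C)C#C)c(C(=O)c2cccc(OC(=O)C(C)(C)C)c2)c(OC(C)(C)C#C)c1 | intermediate
12 | 3-[4-methoxy-2-(2-methylbut-3-en-2-yloxy)-6-(2-methylbut-3-yn-2-yloxy)benzoyl]phenyl pivalate | COc1cc(OC(C)(C)C=C)c(C(=O)c2cccc(OC(=O)C(C)(C)C)c2)c(OC(C)(C)C#C)c1 | intermediate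
13 | 3-[4-methoxy-2,6-bis(2-methylbut-3-en-2-yloxy)benzoyl]phenyl pivalate (key-step precursor) | COc1cc(OC(C)(C)C=C)c(C(=O)c2cccc(OC(=O)C(C)(C)C)c2)c(OC(C)(C)C=C)c1 | intermediate
14 | 3-[2-hydroxy-4-methoxy-3-(3-methylbut-2-enyl)-6-(2-methylbut-3-en-2-yloxy)benzoyl]phenyl pivalate | COc1cc(OC(C)(C)C=C)c(C(=O)c2cccc(OC(=O)C(C)(C)C)c2)c(O)c1CC=C(C)C | intermediate
15 | 3-[2,6-dihydroxy-4-methoxy-3,5-bis(3-methylbut-2-enyl)benzoyl]phenyl pivalate (key-step product) | COc1c(CC=C(C)C)c(O)c(C(=O)c2cccc(OC(=O)C(C)(C)C)c2)c(O)c1CC=C(C)C | intermediate
16 | [2,6-dihydroxy-4-methoxy-3,5-bis(3-methylbut-2-enyl)phenyl](3-hydroxyphenyl)methanone | COc1c(CC=C(C)C)c(O)c(C(=O)c2cccc(O)c2)c(O)c1CC=C(C)C | target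

Total step count: 7. Longest linear sequence: 7 steps (1 → 2 → 5 → 7 → 11 → 13 → 15 → 16).

Steps most likely to fail

Step 4. The double etherification may stall at mono-ether 10, because the remaining phenol is crowded and hydrogen-bonded to the ketone, or be eroded by premature propargyl Claisen rearrangement to chromenes. The fallback sets out from 7 and bypasses the alkyne stage. It would treat 7 with two equivalents of tert-butyl 2-methylbut-3-en-2-yl carbonate F1 (made from 2-methylbut-3-en-2-ol with n-BuLi, then Boc2O, in THF) and catalytic Pd(PPh3)4 in THF at 0 °C. This decarboxylative Tsuji–Trost O-allylation is known to give the branched 1,1-dimethylallyl aryl ether under kinetic control, because the phenoxide attacks the tertiary terminus of the dimethylallyl palladium complex. It comes back to the route at 13 and makes 11 and the semihydrogenation unnecessary.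

Step 6. Heterolysis of the tertiary allylic C–O bonds (loss of isoprene) may outrun the sigmatropic shift, or the liberated ortho-prenyl phenols may cyclise onto their alkenes. The fallback sets out from 7 and introduces both prenyl groups by direct C-alkylation with two equivalents of 1-bromo-3-methylbut-2-ene and DBU in THF at 0 °C → rt. C-Prenylation of acylphloroglucinol-type phenoxides is a known, if less selective, reaction type, and C3 and C5 are the only free ring carbons. It comes back to the route at 15 and makes no compound outside the list (F0).

Step 3. The second ortho demethylation may stop at the mono-phenol stage, or forcing it may begin to cleave the C4 methyl ether. The fallback sets out from acid chloride 4 (generated from 2 as in step 2). Friedel–Crafts acylation of phloroglucinol (benzene-1,3,5-triol) with AlCl3 in PhNO2/CH2Cl2 would give 3-(2,4,6-trihydroxybenzoyl)phenyl pivalate F2. Mono-O-methylation with MeI (1 equiv) and K2CO3 in acetone should then take place at the C4 hydroxyl, which is the most acidic, unhindered and not hydrogen-bonded to the ketone. It comes back to the route at 7.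

Further compounds
F1 | step 4 | tert-butyl 2-methylbut-3-en-2-yl carbonate | CC(C)(C)OC(=O)OC(C)(C)C=C
F0 | step 6 | none | none
F2 | step 3 | 3-(2,4,6-trihydroxybenzoyl)phenyl pivalate | CC(C)(C)C(=O)Oc1cccc(C(=O)c2c(O)cc(O)cc2O)c1
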